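**Plan**

1. Retrosynthetic cuts, in order: the C11–C20 epoxide, the C6–Cl/C5=C16 unit and the C2/C14 esters (back to a 5E-olefin, an 11(20)-methylene and a 2,14-diol); then the lactone C7–O bond and the ring bond C6–C7 (iodoalkene + aldehyde); then C8–C9 (enolate + aldehyde); last C10–C11 of the cyclohexane.
2. Enabling feature: C1 carries two constitutionally identical, homochiral arms, C14(O)–C13–C12–C11(–C20) and C2(O)–C3–C4–C5(–C6). Before C10–C11 exists, C1 is therefore not a stereocentre and a (5S,7S)-diyne diol made from an achiral 1,3-diketone suffices. C10 is α to the C9 carbonyl and C8 is fully substituted, so only C10 can be enolised.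
3. Forward: 3-methylpentane-2,4-dione is propargylated at each terminal methyl in turn and allylated, reduced twice (CBS) and protected as the acetonide; the derived aldehyde is joined to a dioxolanone made from (S)-malic acid. Ring A (C1, C10–C14) is then closed by gold-catalysed 6-exo-dig addition of the C9 silyl enol ether to one of the two diastereotopic alkynes.
4. The untouched alkyne becomes the (E)-iodoalkene that closes the ten-membered ring at C6–C7 onto a C7 aldehyde. Lactonisation, ester adjustment, ene oxygenation with chloride inversion at C6, and epoxidation of the 11(20)-olefin finish the route.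
5. Stereochemistry: C2/C14 from the CBS catalyst; C8/C17 from (S)-malic acid (anti methylation, self-regeneration of C8); C1/C10 from the key step; C9 by Felkin–Anh reduction; C7 in the chromium-mediated closure; C6 by SN2 inversion; C11 by epoxidation anti to the axial C15 methyl.

Key step: step 15

Remark on the chemistry: briarane numbering is used (C1 quaternary with methyl C15; C2–C10 complete the ten-membered ring; C11–C14 complete ring A; C16 on C5; C20 on C11; lactone C17(C18)–C19). β is the face of ring A that carries C15. Where descriptors in a name could shift with substituent changes, the SMILES is authoritative.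

**Route**

Step 1
Reactants: 1 3-methylpentane-2,4-dione; 2 3-bromo-1-(trimethylsilyl)prop-1-yne
Product: 3 3-methyl-8-(trimethylsilyl)oct-7-yne-2,4-dione
Conditions: LiN(i-Pr)2 (2.1 equiv), THF, −78 to 0 °C; then 2 (1.0 equiv), −78 to 0 °C; aq. NH4Cl
Reagents that add atoms: none
Why: γ-alkylation of a 1,3-diketone dianion (Hauser type), which reacts at the terminal methyl carbon, the silyl cap blocking SN2′ attack and acetylide formation.

Step 2
Reactants: 3 3-methyl-8-(trimethylsilyl)oct-7-yne-2,4-dione; 2 3-bromo-1-(trimethylsilyl)prop-1-yne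
Product: 4 6-methyl-1,11-bis(trimethylsilyl)undeca-1,10-diyne-5,7-dione
Conditions: LiN(i-Pr)2 (2.1 equiv), THF, −78 to 0 °C; then 2 (1.05 equiv), −78 °C to rt; aq. NH4Cl
Reagents that add atoms: none
Why: second γ-alkylation of a 1,3-diketone dianion, which forms at the remaining methyl group in preference to the more substituted C5 methylene and so gives the symmetrical diyne dione.

Step 3
Reactants: 4 6-methyl-1,11-bis(trimethylsilyl)undeca-1,10-diyne-5,7-dione; 5 allyl methyl carbonate
Product: 6 6-methyl-6-(prop-2-en-1-yl)-1,11-bis(trimethylsilyl)undeca-1,10-diyne-5,7-dione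
Conditions: Pd(PPh3)4 (2 mol %), THF, rt
Reagents that add atoms: none
Why: Tsuji–Trost allylation with zerovalent palladium, in which the methoxide released from the carbonate deprotonates the 2-methyl-1,3-diketone and C-allylation builds the (still achiral) quaternary C1.

Step 4
Reactants: 6 6-methyl-6-(prop-2-en-1-yl)-1,11-bis(trimethylsilyl)undeca-1,10-diyne-5,7-dione
Product: 7 (5S,7S)-6-methyl-6-(prop-2-en-1-yl)-1,11-bis(trimethylsilyl)undeca-1,10-diyne-5,7-diol
Conditions: (R)-2-methyl-CBS-oxazaborolidine (0.5 equiv), catecholborane (3 equiv), toluene, −78 °C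
Reagents that add atoms: none
Why: twofold Corey–Bakshi–Shibata reduction in which the quaternary carbon is the large and the CH2 chain the small ketone substituent, so the (R)-catalyst should set both carbinols S (future C2 and C14) without touching the olefin or alkynes.

Step 5
Reactants: 7 (5S,7S)-6-methyl-6-(prop-2-en-1-yl)-1,11-bis(trimethylsilyl)undeca-1,10-diyne-5,7-diol
Product: 8 (5S,7S)-6-methyl-6-(prop-2-en-1-yl)undeca-1,10-diyne-5,7-diol
Conditions: K2CO3 (0.2 equiv), MeOH, rt
Reagents that add atoms: none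
Why: base-catalysed methanolysis of the two alkynyl C–Si bonds, done at the diol stage because the diketone would be open to retro-Claisen cleavage.

Step 6
Reactants: 8 (5S,7S)-6-methyl-6-(prop-2-en-1-yl)undeca-1,10-diyne-5,7-diol
Product: 9 (4S,6S)-4,6-di(but-3-yn-1-yl)-2,2,5-trimethyl-5-(prop-2-en-1-yl)-1,3-dioxane
Conditions: 2,2-dimethoxypropane, PPTS (cat.), CH2Cl2, rt
Reagents that add atoms: 2,2-dimethoxypropane COC(C)(C)OC
Why: acetonide formation of the anti-1,3-diol, whose trans-4,6-disubstituted 2,2-dimethyl-1,3-dioxane should adopt the twist-boat that is exploited in step 15.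

Step 7
Reactants: 9 (4S,6S)-4,6-di(but-3-yn-1-yl)-2,2,5-trimethyl-5-(prop-2-en-1-yl)-1,3-dioxane
Product: 10 2-[(4S,6S)-4,6-di(but-3-yn-1-yl)-2,2,5-trimethyl-1,3-dioxan-5-yl]acetaldehyde
Conditions: OsO4 (2 mol %), NaIO4 (4 equiv), 2,6-lutidine, dioxane/H2O, rt
Reagents that add atoms: sodium periodate [Na+].[O-]I(=O)(=O)=O; water O
Why: Lemieux–Johnson cleavage of the terminal olefin, which reacts far faster than the terminal alkynes, gives the C9 aldehyde with C10 as its α-carbon.

Step 8
Reactants: 11 diethyl (S)-malate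
Product: 12 diethyl (2S,3R)-2-hydroxy-3-methylbutanedioate
Conditions: LiN(i-Pr)2 (2.2 equiv), THF, −78 to −20 °C; MeI, −78 °C to rt
Reagents that add atoms: iodomethane CI
Why: Fráter–Seebach alkylation of the alkoxide enolate dianion, which should methylate anti to the alkoxide and so set C17 (R) next to the future C8.

Step 9
Reactants: 12 diethyl (2S,3R)-2-hydroxy-3-methylbutanedioate
Product: 13 (2S,3R)-2-hydroxy-3-methylbutanedioic acid
Conditions: LiOH·H2O (3 equiv), THF/H2O, 0 °C to rt; then HCl to pH 1
Reagents that add atoms: lithium hydroxide [Li+].[OH-]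
Why: mild saponification of both esters, under which the α-hydroxy and α-methyl centres should not epimerise.

Step 10
Reactants: 13 (2S,3R)-2-hydroxy-3-methylbutanedioic acid
Product: 14 (2R)-2-[(2S,4S)-2-tert-butyl-5-oxo-1,3-dioxolan-4-yl]propanoic acid
Conditions: t-BuCHO, TsOH·H2O (cat.), H2SO4 (cat.), pentane, reflux, water separator
Reagents that add atoms: pivalaldehyde CC(C)(C)C=O
Why: acetalisation of the α-hydroxy acid with pivalaldehyde gives the five-membered cis-dioxolanone under thermodynamic control, storing the C8 configuration in the acetal centre.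

Step 11
Reactants: 14 (2R)-2-[(2S,4S)-2-tert-butyl-5-oxo-1,3-dioxolan-4-yl]propanoic acid
Product: 15 tert-butyl (2R)-2-[(2S,4S)-2-tert-butyl-5-oxo-1,3-dioxolan-4-yl]propanoate
Conditions: isobutene, H2SO4 (cat.), CH2Cl2, rt, sealed vessel
Reagents that add atoms: isobutene CC(C)=C
Why: acid-catalysed addition of the acid to isobutene gives the C19 tert-butyl ester, chosen to survive borohydride and to resist premature lactonisation.

Step 12
Reactants: 10 2-[(4S,6S)-4,6-di(but-3-yn-1-yl)-2,2,5-trimethyl-1,3-dioxan-5-yl]acetaldehyde; 15 tert-butyl (2R)-2-[(2S,4S)-2-tert-butyl-5-oxo-1,3-dioxolan-4-yl]propanoate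
Product: 16 tert-butyl (2R)-2-[(2S,4R)-2-tert-butyl-4-{2-[(4S,6S)-4,6-di(but-3-yn-1-yl)-2,2,5-trimethyl-1,3-dioxan-5-yl]-1-hydroxyethyl}-5-oxo-1,3-dioxolan-4-yl]propanoate (both C9 epimers)
Conditions: LiN(SiMe3)2 (1.1 equiv), THF, −78 °C; then 10, −78 °C; AcOH quench at −78 °C
Reagents that add atoms: none
Why: aldol addition of the dioxolanone enolate (self-regeneration of stereocentres), in which the aldehyde enters anti to the tert-butyl group so that C9 replaces the former C8 hydrogen with retention; the C9 configuration is irrelevant because it is oxidised next.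

Step 13
Reactants: 16 aldol adduct (both C9 epimers)
Product: 17 tert-butyl (2R)-2-[(2S,4R)-2-tert-butyl-4-{[(4S,6S)-4,6-di(but-3-yn-1-yl)-2,2,5-trimethyl-1,3-dioxan-5-yl]acetyl}-5-oxo-1,3-dioxolan-4-yl]propanoate
Conditions: Dess–Martin periodinane, NaHCO3, CH2Cl2, rt
Reagents that add atoms: none
Why: Dess–Martin oxidation converges both epimers to the C9 ketone, which is flanked by the quaternary C8 and can enolise only towards C10.

Step 14
Reactants: 17 C9 ketone
Product: 18 (Z)-C9 tert-butyldimethylsilyl enol ether of 17 (C9=C10; silyloxy group cis to C1)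
Conditions: TBSOTf (1.3 equiv), Et3N (3 equiv), CH2Cl2, −78 to 0 °C
Reagents that add atoms: tert-butyldimethylsilyl triflate CC(C)(C)[Si](C)(C)OS(=O)(=O)C(F)(F)F
Why: soft enolisation gives the only possible regioisomer and the thermodynamically preferred Z geometry, with the two fully substituted carbons C8 and C1 trans.

Step 15
Reactants: 18 (Z)-silyl enol ether
Product: 19 ring-A ketone: cyclohexane C1/C10–C14 with 11(20)-exo-methylene; C15 β on C1; H-10 α; cis-fused 2,14-O-isopropylidene acetal (O-14 α); C9 ketone bound to C4 of the (2S,4R)-dioxolanone; but-3-yn-1-yl on C2 (S)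
Conditions: [(t-Bu)2(2-biphenylyl)P]Au(NCMe)SbF6 (5 mol %), MeOH (2 equiv), CH2Cl2, 0 °C to rt
Reagents that add atoms: none
Why: Cationic monovalent gold π-activates a terminal alkyne, C10 of the silyl enol ether attacks its internal carbon anti to gold, and transfer of the silyl group to methanol followed by protodeauration releases the C9 ketone with the C11=C20 exocyclic methylene; the closest known reaction type is the gold-catalysed Conia-ene-type carbocyclisation of silyl enol ethers onto alkynes. Ring A is closed in the 6-exo-dig mode through a chair in which C9 is equatorial. C10 is controlled by allylic 1,3-strain in the Z-enol ether, which holds the C15 methyl in the enol plane so that it ends axial and trans to H-10. C1 becomes a stereocentre by the choice between the two diastereotopic butynyl arms: in the twist-boat of the trans-4,6-disubstituted 2,2-dimethyl-1,3-dioxane the ring torsion at each bond to C1 is about 30°, so C10 is synclinal to the arm cis to it and close to 90° from the other, and closure onto the cis arm should give the cis-fused dioxane (C15 and H-14 cis, O-14 axial), which is the target arrangement of C1 relative to C2 and C14. The step needs group selectivity between the arms and regioselective enolisation; the acetonide should secure the first and the fully substituted C8 secures the second, while the second alkyne is left untouched for the ten-membered ring.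

Step 16
Reactants: 19 ring-A ketone
Product: 21 (9S)-C7,C8,C9-triol (C7 primary alcohol; C8 tertiary alcohol; tert-butyl ester and acetonide intact), via 9-hydroxy dioxolanone 20 (not isolated)
Conditions: LiBH4 (4 equiv), THF, −20 to 0 °C
Reagents that add atoms: none
Why: borohydride should add to the C9 ketone on the face favoured both by the Felkin–Anh model at C10 (anti to the quaternary C1, C11 inside) and by lithium chelation to the C8 acetal oxygen (attack past the ring carbonyl, not past the branched C17) to give the 9S alcohol, and then reduces the acyl-acetal carbonyl to the C7 alcohol with loss of the pivalaldehyde unit, the hindered tert-butyl ester being left alone at this temperature.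

Step 17
Reactants: 21 triol
Product: 22 7-O-triethylsilyl ether of 21
Conditions: TESCl (1.1 equiv), imidazole, CH2Cl2, −20 °C
Reagents that add atoms: chlorotriethylsilane CC[Si](CC)(CC)Cl
Why: silylation is selective for the primary C7 hydroxyl over the hindered secondary C9 and tertiary C8 hydroxyls.

Step 18
Reactants: 22 7-O-triethylsilyl ether
Product: 23 (E)-iodoalkene: the C2 side chain is now (E)-4-iodo-3-methylbut-3-en-1-yl (C3–C4–C5(C16)=C6–I)
Conditions: AlMe3 (5 equiv), (C5H5)2ZrCl2 (0.5 equiv), H2O (1 equiv), CH2Cl2, −23 °C; then I2, THF, −23 °C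
Reagents that add atoms: trimethylaluminium C[Al](C)C; iodine II
Why: Negishi carboalumination adds methyl (C16) and aluminium syn across the terminal alkyne with methyl on the internal carbon, and iodinolysis with retention gives the E-iodoalkene; the 1,1-disubstituted olefin is inert and the two hydroxyls are carried as aluminium alkoxides.

Step 19
Reactants: 23 (E)-iodoalkene
Product: 24 9-O-acetate of 23
Conditions: Ac2O, DMAP (cat.), pyridine, CH2Cl2, rt
Reagents that add atoms: acetic anhydride CC(=O)OC(C)=O
Why: only the secondary C9 hydroxyl is acylated (the tertiary C8 hydroxyl is inert), which installs the final C9 acetate and blocks O-9 from competing for the lactone carbonyl later.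

Step 20
Reactants: 24 9-O-acetate
Product: 25 C7 aldehyde (α-tertiary-hydroxy aldehyde; C8 fully substituted)
Conditions: (COCl)2, DMSO, CH2Cl2, −78 to −30 °C; Et3N, −78 °C to rt
Reagents that add atoms: none
Why: Swern conditions cleave a primary triethylsilyl ether and oxidise it in the same operation, giving an aldehyde that cannot enolise because C8 is fully substituted.

Step 21
Reactants: 25 C7 aldehyde
Product: 26 ten-membered (5E)-olefin with C7–OH configured as the lactone oxygen of the target (7S by descriptor); 9-OAc; 8-OH; tert-butyl ester; 2,14-acetonide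
Conditions: CrCl2 (10 equiv), NiCl2 (0.1 equiv), DMSO/THF, 0.002 M, rt
Reagents that add atoms: none
Why: Nozaki–Hiyama–Kishi macrocyclisation forms C6–C7 with retention of the E geometry, and addition anti to the C8–O bond (polar Felkin–Anh) with the ring tether holding C9 gauche to the incoming alkenyl group should give the required C7 configuration.

Step 22
Reactants: 26 ten-membered allylic alcohol
Product: 27 7,19-lactone 2,14-diol (5E-olefin; 9-OAc; 8-OH)
Conditions: TsOH·H2O (0.2 equiv), wet CH2Cl2, rt
Reagents that add atoms: none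
Why: acid-catalysed lactonisation of the γ-hydroxy tert-butyl ester can engage only O-7 because O-9 is acetylated, and the strained twist-boat acetonide is hydrolysed in the same operation.

Step 23
Reactants: 27 lactone diol
Product: 29 14-O-acetate with free C2 hydroxyl, via cyclic orthoacetate 28 (not isolated)
Conditions: MeC(OMe)3, camphorsulfonic acid (cat.), CH2Cl2, rt; then 80% aq. AcOH, rt
Reagents that add atoms: trimethyl orthoacetate CC(OC)(OC)OC; water O
Why: the 2,14-diol forms a six-membered cyclic orthoester whose hydrolytic opening should follow the known preference of cyclic orthoester hydrolysis for placing the ester on the more hindered, axial ring oxygen (O-14) and leaving the exocyclic one (O-2) free.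

Step 24
Reactants: 29 14-O-acetate
Product: 30 2-O-isobutyrate (5E-olefin; 9,14-di-OAc; 8-OH; 11(20)-methylene)
Conditions: i-PrCOCl, pyridine, DMAP (cat.), CH2Cl2, 0 °C to rt
Reagents that add atoms: 2-methylpropanoyl chloride CC(C)C(Cl)=O
Why: the only acylable hydroxyl is the secondary one at C2, the tertiary C8 hydroxyl being inert under these conditions.

Step 25
Reactants: 30 2-O-isobutyrate
Product: 32 (6R)-allylic alcohol with C5=C16 exocyclic methylene, via allylic hydroperoxide 31 (not isolated)
Conditions: O2, tetraphenylporphyrin (cat.), visible light, CH2Cl2, 0 °C; then PPh3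
Reagents that add atoms: oxygen O=O
Why: Schenck ene reaction of singlet oxygen at the trisubstituted olefin (the 1,1-disubstituted one is far slower) bonds oxygen to C6 with hydrogen taken from C16 on the crowded side, and attack on the exposed face of the E-cyclodecene should place the oxygen syn to O-7, giving the 6R alcohol after reduction.

Step 26
Reactants: 32 (6R)-allylic alcohol
Product: 33 (6S)-chloride (5(16)- and 11(20)-methylenes; all esters in place)
Conditions: PPh3, hexachloroacetone, CH2Cl2, −20 to 0 °C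
Reagents that add atoms: hexachloroacetone ClC(Cl)(Cl)C(=O)C(Cl)(Cl)Cl
Why: Appel-type chlorination of a secondary allylic alcohol with this reagent pair proceeds by SN2 with inversion and without allylic transposition, giving the 6S chloride anti to O-7.

Step 27
Reactants: 33 (6S)-chloride
Product: 34 target compound
Conditions: mCPBA, NaHCO3, CH2Cl2, 0 °C
Reagents that add atoms: 3-chloroperbenzoic acid OOC(=O)c1cccc(Cl)c1
Why: Prilezhaev epoxidation should select the 11(20)-olefin over the 5(16)-olefin deactivated by the allylic chlorine, and attack from the α face, away from the syn-axial C15 methyl, gives the 11R spiro-epoxide.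

**Compound list**

1 | 3-methylpentane-2,4-dione | CC(=O)C(C)C(C)=O | starting material
2 | 3-bromo-1-(trimethylsilyl)prop-1-yne | C[Si](C)(C)C#CCBr | starting material
3 | 3-methyl-8-(trimethylsilyl)oct-7-yne-2,4-dione | CC(=O)C(C)C(=O)CCC#C[Si](C)(C)C | intermediate
4 | 6-methyl-1,11-bis(trimethylsilyl)undeca-1,10-diyne-5,7-dione | C[Si](C)(C)C#CCCC(=O)C(C)C(=O)CCC#C[Si](C)(C)C | intermediate
5 | allyl methyl carbonate | C=CCOC(=O)OC | starting material
6 | 6-methyl-6-(prop-2-en-1-yl)-1,11-bis(trimethylsilyl)undeca-1,10-diyne-5,7-dione | C=CCC(C)(C(=O)CCC#C[Si](C)(C)C)C(=O)CCC#C[Si](C)(C)C | intermediate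
7 | (5S,7S)-6-methyl-6-(prop-2-en-1-yl)-1,11-bis(trimethylsilyl)undeca-1,10-diyne-5,7-diol | C=CCC(C)([C@@H](O)CCC#C[Si](C)(C)C)[C@@H](O)CCC#C[Si](C)(C)C | intermediate
8 | (5S,7S)-6-methyl-6-(prop-2-en-1-yl)undeca-1,10-diyne-5,7-diol | C=CCC(C)([C@@H](O)CCC#C)[C@@H](O)CCC#C | intermediate
9 | (4S,6S)-4,6-di(but-3-yn-1-yl)-2,2,5-trimethyl-5-(prop-2-en-1-yl)-1,3-dioxane | C=CCC1(C)[C@H](CCC#C)OC(C)(C)O[C@H]1CCC#C | intermediate
10 | 2-[(4S,6S)-4,6-di(but-3-yn-1-yl)-2,2,5-trimethyl-1,3-dioxan-5-yl]acetaldehyde | O=CCC1(C)[C@H](CCC#C)OC(C)(C)O[C@H]1CCC#C | intermediate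
11 | diethyl (S)-malate | CCOC(=O)C[C@H](O)C(=O)OCC | starting material
12 | diethyl (2S,3R)-2-hydroxy-3-methylbutanedioate | CCOC(=O)[C@H](C)[C@H](O)C(=O)OCC | intermediate
13 | (2S,3R)-2-hydroxy-3-methylbutanedioic acid | OC(=O)[C@H](C)[C@H](O)C(=O)O | intermediate
14 | (2R)-2-[(2S,4S)-2-tert-butyl-5-oxo-1,3-dioxolan-4-yl]propanoic acid | [C@@H]1(C(C)(C)C)OC(=O)[C@@H](O1)[C@@H](C)C(=O)O | intermediate
15 | tert-butyl (2R)-2-[(2S,4S)-2-tert-butyl-5-oxo-1,3-dioxolan-4-yl]propanoate | [C@@H]1(C(C)(C)C)OC(=O)[C@@H](O1)[C@@H](C)C(=O)OC(C)(C)C | intermediate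
16 | tert-butyl (2R)-2-[(2S,4R)-2-tert-butyl-4-{2-[(4S,6S)-4,6-di(but-3-yn-1-yl)-2,2,5-trimethyl-1,3-dioxan-5-yl]-1-hydroxyethyl}-5-oxo-1,3-dioxolan-4-yl]propanoate, both C9 epimers | [C@@H]1(C(C)(C)C)OC(=O)[C@](O1)(C(O)CC2(C)[C@H](CCC#C)OC(C)(C)O[C@H]2CCC#C)[C@@H](C)C(=O)OC(C)(C)C | intermediate
17 | tert-butyl (2R)-2-[(2S,4R)-2-tert-butyl-4-{[(4S,6S)-4,6-di(but-3-yn-1-yl)-2,2,5-trimethyl-1,3-dioxan-5-yl]acetyl}-5-oxo-1,3-dioxolan-4-yl]propanoate | [C@@H]1(C(C)(C)C)OC(=O)[C@](O1)(C(=O)CC2(C)[C@H](CCC#C)OC(C)(C)O[C@H]2CCC#C)[C@@H](C)C(=O)OC(C)(C)C | intermediate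
18 | (Z)-C9 tert-butyldimethylsilyl enol ether of 17 (C9=C10, silyloxy cis to C1) | [C@@H]1(C(C)(C)C)OC(=O)[C@](O1)(/C(O[Si](C)(C)C(C)(C)C)=C/C2(C)[C@H](CCC#C)OC(C)(C)O[C@H]2CCC#C)[C@@H](C)C(=O)OC(C)(C)C | intermediate
19 | ring-A ketone: cyclohexane C1/C10–C14 with 11(20)-exo-methylene, C15 β, H-10 α, cis-fused 2,14-O-isopropylidene (O-14 α); C9 ketone on C4 of the (2S,4R)-2-tert-butyl-5-oxo-1,3-dioxolane that also bears (R)-CH(CH3)CO2t-Bu; but-3-yn-1-yl on C2 (S) | C#CCC[C@@H]3OC(C)(C)O[C@H]4CCC(=C)[C@H](C(=O)[C@]5(O[C@H](C(C)(C)C)OC5=O)[C@@H](C)C(=O)OC(C)(C)C)[C@@]34C | intermediate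
20 | (9S)-alcohol of 19, dioxolanone intact | C#CCC[C@@H]3OC(C)(C)O[C@H]4CCC(=C)[C@H]([C@H](O)[C@]5(O[C@H](C(C)(C)C)OC5=O)[C@@H](C)C(=O)OC(C)(C)C)[C@@]34C | intermediate
21 | (9S)-triol: C7 primary alcohol, C8 tertiary alcohol, C9 secondary alcohol; (17R)-tert-butyl ester; ring A and acetonide as in 19 | C#CCC[C@@H]3OC(C)(C)O[C@H]4CCC(=C)[C@H]([C@H](O)[C@](CO)(O)[C@@H](C)C(=O)OC(C)(C)C)[C@@]34C | intermediate
22 | 7-O-triethylsilyl ether of 21 | C#CCC[C@@H]3OC(C)(C)O[C@H]4CCC(=C)[C@H]([C@H](O)[C@](CO[Si](CC)(CC)CC)(O)[C@@H](C)C(=O)OC(C)(C)C)[C@@]34C | intermediate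
23 | (E)-iodoalkene: 22 with the C2 chain converted to (E)-4-iodo-3-methylbut-3-en-1-yl | I/C=C(C)/CC[C@@H]3OC(C)(C)O[C@H]4CCC(=C)[C@H]([C@H](O)[C@](CO[Si](CC)(CC)CC)(O)[C@@H](C)C(=O)OC(C)(C)C)[C@@]34C | intermediate
24 | 9-O-acetate of 23 | I/C=C(C)/CC[C@@H]3OC(C)(C)O[C@H]4CCC(=C)[C@H]([C@H](OC(C)=O)[C@](CO[Si](CC)(CC)CC)(O)[C@@H](C)C(=O)OC(C)(C)C)[C@@]34C | intermediate
25 | C7 aldehyde: 24 with CH2OSiEt3 replaced by CHO | I/C=C(C)/CC[C@@H]3OC(C)(C)O[C@H]4CCC(=C)[C@H]([C@H](OC(C)=O)[C@](C=O)(O)[C@@H](C)C(=O)OC(C)(C)C)[C@@]34C | intermediate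
26 | ten-membered (5E)-olefin: 7-OH (configured as the target lactone oxygen), 8-OH, 9-OAc, (17R)-tert-butyl ester, 2,14-O-isopropylidene, 11(20)-methylene | [C@H]12CC/C(C)=C/[C@H](O)[C@@](O)([C@@H](C)C(=O)OC(C)(C)C)[C@@H](OC(C)=O)[C@H]3C(=C)CC[C@H](OC(C)(C)O2)[C@]13C | intermediate
27 | 7,19-lactone 2,14-diol: (5E)-olefin, 8-OH, 9-OAc, 11(20)-methylene | [C@H]1(O)CC/C(C)=C/[C@@H]2OC(=O)[C@H](C)[C@@]2(O)[C@@H](OC(C)=O)[C@H]3C(=C)CC[C@H](O)[C@]13C | intermediate
28 | 2,14-O-(1-methoxyethylidene) cyclic orthoacetate of 27, both epimers at the orthoester carbon | [C@H]12CC/C(C)=C/[C@@H]4OC(=O)[C@H](C)[C@@]4(O)[C@@H](OC(C)=O)[C@H]3C(=C)CC[C@H](OC(C)(OC)O2)[C@]13C | intermediate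
29 | 14-O-acetate of 27 with free C2 hydroxyl | [C@H]1(O)CC/C(C)=C/[C@@H]2OC(=O)[C@H](C)[C@@]2(O)[C@@H](OC(C)=O)[C@H]3C(=C)CC[C@H](OC(C)=O)[C@]13C | intermediate
30 | 2-O-isobutyrate of 29 | [C@H]1(OC(=O)C(C)C)CC/C(C)=C/[C@@H]2OC(=O)[C@H](C)[C@@]2(O)[C@@H](OC(C)=O)[C@H]3C(=C)CC[C@H](OC(C)=O)[C@]13C | intermediate
31 | (6R)-6-hydroperoxide with C5=C16 exocyclic methylene | C=C1CC[C@H](OC(=O)C(C)C)[C@@]2(C)[C@@H](OC(C)=O)CCC(=C)[C@@H]2[C@H](OC(C)=O)[C@]2(O)[C@@H](C)C(=O)O[C@H]2[C@@H]1OO | intermediate
32 | (6R)-allylic alcohol with C5=C16 exocyclic methylene | C=C1CC[C@H](OC(=O)C(C)C)[C@@]2(C)[C@@H](OC(C)=O)CCC(=C)[C@@H]2[C@H](OC(C)=O)[C@]2(O)[C@@H](C)C(=O)O[C@H]2[C@@H]1O | intermediate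
33 | (6S)-chloride: 11(20)-deoxy precursor of the target | C=C1CC[C@H](OC(=O)C(C)C)[C@@]2(C)[C@@H](OC(C)=O)CCC(=C)[C@@H]2[C@H](OC(C)=O)[C@]2(O)[C@@H](C)C(=O)O[C@H]2[C@H]1Cl | intermediate
34 | CNP0284862.1 | C=C1CC[C@H](OC(=O)C(C)C)[C@@]2(C)[C@@H](OC(C)=O)CC[C@]3(CO3)[C@@H]2[C@H](OC(C)=O)[C@]2(O)[C@@H](C)C(=O)O[C@H]2[C@H]1Cl | target

**Count and risks**

Total step count: 27. Longest linear sequence: 23 steps (steps 1–7, then 12–27); the malic acid branch is steps 8–11.

Three steps most likely to fail:

Step 15. What may go wrong: gold-mediated hydration or hydroalkoxylation of the terminal alkynes and protodesilylation of the enol ether may outrun C–C bond formation. The fallback sets out from 18 and returns at 19. N-iodosuccinimide in THF at −78 °C should convert the silyl enol ether into the α-iodo ketone tert-butyl (2R)-2-[(2S,4R)-2-tert-butyl-4-{[(4S,6S)-4,6-di(but-3-yn-1-yl)-2,2,5-trimethyl-1,3-dioxan-5-yl]iodoacetyl}-5-oxo-1,3-dioxolan-4-yl]propanoate F1. Bu3SnH with Et3B and air in toluene at 0 °C should then generate the C10 α-keto radical, which closes ring A by a 6-exo-dig cyclisation onto the alkyne that the twist-boat acetonide holds next to it. Reduction of the vinyl radical gives the exocyclic methylene of 19 under neutral conditions that leave the other alkyne alone.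

Step 21. What may go wrong: poor facial selectivity in the addition of the alkenylchromium to the C7 aldehyde. The fallback sets out from 25 and returns at 26. The ring closure is run as in step 21 and the product mixture, containing 26 and the C7 epimer of 26 F2, is oxidised with Dess–Martin periodinane to the ten-membered 5-en-7-one F3. Reduction with (R)-2-methyl-CBS-oxazaborolidine and catecholborane at −78 °C, with the fully substituted C8 acting as the large group, should deliver 26 under reagent control.

Step 25. What may go wrong: singlet oxygen may attack the alkene face anti to the lactone oxygen, which would give the 6S alcohol and, after inversion, the wrong chloride. The fallback sets out from 30 and returns at 33. An electrophile with that facial preference can deliver chlorine directly: ene-type chlorination of 30 with hypochlorous acid, generated from Ca(OCl)2 and solid CO2 in CH2Cl2/H2O at 0 °C, should react first at the more nucleophilic trisubstituted olefin, put chlorine on C6 from the same face with loss of a C16 hydrogen and give 33 in one operation. This fallback makes no new compound (F0).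

**Further compounds**

F1 | step 15 | tert-butyl (2R)-2-[(2S,4R)-2-tert-butyl-4-{[(4S,6S)-4,6-di(but-3-yn-1-yl)-2,2,5-trimethyl-1,3-dioxan-5-yl]iodoacetyl}-5-oxo-1,3-dioxolan-4-yl]propanoate, both C10 epimers | [C@@H]1(C(C)(C)C)OC(=O)[C@](O1)(C(=O)C(I)C2(C)[C@H](CCC#C)OC(C)(C)O[C@H]2CCC#C)[C@@H](C)C(=O)OC(C)(C)C
F2 | step 21 | C7 epimer of 26 | [C@H]12CC/C(C)=C/[C@@H](O)[C@@](O)([C@@H](C)C(=O)OC(C)(C)C)[C@@H](OC(C)=O)[C@H]3C(=C)CC[C@H](OC(C)(C)O2)[C@]13C
F3 | step 21 | ten-membered (5E)-5-en-7-one corresponding to 26 | [C@H]12CC/C(C)=C/C(=O)[C@@](O)([C@@H](C)C(=O)OC(C)(C)C)[C@@H](OC(C)=O)[C@H]3C(=C)CC[C@H](OC(C)(C)O2)[C@]13C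
F0 | step 25 | none | none
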